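**Assumption:** (R)-benzyl glycidyl ether (4), 5-hydroxyvanillin (6) and 2'-hydroxy-4',6'-bis(benzyloxy)acetophenone (8) are taken as catalogue items; 8 is otherwise one benzylation from phloroacetophenone. The target SMILES is read as the trans-(2R,3R)-benzodioxane.

## Retrosynthetic overview

1. Palstatin ⇒ seco-phenol 11 by opening the benzylic C–O bond of the benzodioxane; forward, this is an anodic quinone-methide cyclisation, with the trans relationship set by the existing C–O stereocentre.
2. 11 ⇒ perbenzylated flavone 10 (hydrogenolysis) ⇒ chalcone 9 (I2/DMSO) ⇒ aldehyde 7 + acetophenone 8 (Claisen–Schmidt).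
3. 7 ⇒ carbinol 5 + 5-hydroxyvanillin 6 (Mitsunobu, inversion); 5 ⇒ aryl Grignard from 3 + (R)-benzyl glycidyl ether 4, the only source of chirality.
4. Ring order: flavone pyranone ring first (step 5), 1,4-benzodioxane ring last (step 7).

## Route

**Step 1**
Reactants: 1, 4-bromo-2,6-dimethoxyphenol; 2, benzyl bromide
Product: 3, 2-(benzyloxy)-5-bromo-1,3-dimethoxybenzene
Conditions: K2CO3, DMF, 60 °C
Reagents that add atoms: benzyl bromide (2), BrCc1ccccc1
Why: Williamson ether synthesis on the only acidic site masks the phenol for Grignard formation and for the later Mitsunobu step.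

**Step 2**
Reactants: 3, 2-(benzyloxy)-5-bromo-1,3-dimethoxybenzene; 4, (R)-benzyl glycidyl ether
Product: 5, (2R)-1-(benzyloxy)-3-[4-(benzyloxy)-3,5-dimethoxyphenyl]propan-2-ol
Conditions: Mg, THF, 50 °C (I2 initiation); then CuI (10 mol %), 4, THF, −30 → 0 °C
Reagents that add atoms: none (all atoms come from 3 and 4)
Why: Copper-catalysed Grignard opening of a terminal epoxide occurs by SN2 at the unsubstituted carbon, so the purchased stereocentre is untouched and appears as the (R)-carbinol.

**Step 3**
Reactants: 5, the (2R)-carbinol; 6, 3,4-dihydroxy-5-methoxybenzaldehyde (5-hydroxyvanillin)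
Product: 7, 3-hydroxy-5-methoxy-4-{[(2S)-1-(benzyloxy)-3-[4-(benzyloxy)-3,5-dimethoxyphenyl]propan-2-yl]oxy}benzaldehyde
Conditions: PPh3, DIAD, THF (1 M), 0 °C → rt
Reagents that add atoms: none
Why: Mitsunobu etherification proceeds with clean SN2 inversion (R-carbinol → S-aryl ether), and the 4-OH para to the aldehyde (pKa about 7.5 versus about 9.5 for the 3-OH) is the one ionised and alkylated.

**Step 4**
Reactants: 7, the aldehyde; 8, 1-[2,4-bis(benzyloxy)-6-hydroxyphenyl]ethanone
Product: 9, (E)-1-[2,4-bis(benzyloxy)-6-hydroxyphenyl]-3-(3-hydroxy-5-methoxy-4-{[(2S)-1-(benzyloxy)-3-[4-(benzyloxy)-3,5-dimethoxyphenyl]propan-2-yl]oxy}phenyl)prop-2-en-1-one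
Conditions: 50 % aq. KOH (excess), EtOH/THF, rt, 36 h; then dilute HCl
Reagents that add atoms: none
Why: Claisen–Schmidt aldol condensation of a non-enolisable aldehyde gives the thermodynamic E-chalcone; the free meta-phenol only consumes one extra equivalent of base, and the alkyl aryl ether stereocentre is base-stable.

**Step 5**
Reactants: 9, the chalcone
Product: 10, 5,7-bis(benzyloxy)-2-(3-hydroxy-5-methoxy-4-{[(2S)-1-(benzyloxy)-3-[4-(benzyloxy)-3,5-dimethoxyphenyl]propan-2-yl]oxy}phenyl)-4H-chromen-4-one
Conditions: I2 (10 mol %), DMSO, 120 °C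
Reagents that add atoms: none
Why: I2/DMSO oxidative cyclisation (oxa-Michael to the flavanone, then iodine-mediated dehydrogenation with DMSO as terminal oxidant) forms the pyranone ring; a free 3'-OH is tolerated as in the I2-mediated hesperidin → diosmin dehydrogenation, and any 5-O-debenzylated by-product converges in step 6.

**Step 6**
Reactants: 10, the perbenzylated flavone
Product: 11, 5,7-dihydroxy-2-(3-hydroxy-4-{[(2S)-1-hydroxy-3-(4-hydroxy-3,5-dimethoxyphenyl)propan-2-yl]oxy}-5-methoxyphenyl)-4H-chromen-4-one
Conditions: H2 (1 atm), Pd(OH)2/C, THF/MeOH, rt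
Reagents that add atoms: none
Why: Catalytic hydrogenolysis removes all four benzyl ethers; at this stage the molecule has no other benzylic C–O bond, and the flavone C2=C3 bond and the secondary alkyl aryl ether survive at 1 atm.

**Step 7**
Reactants: 11, the seco-pentaol
Product: 12, palstatin, 5,7-dihydroxy-2-[(2R,3R)-3-(4-hydroxy-3,5-dimethoxyphenyl)-2-(hydroxymethyl)-8-methoxy-2,3-dihydro-1,4-benzodioxin-6-yl]-4H-chromen-4-one (trans)
Conditions: undivided cell, graphite felt (+) / Pt (−), +0.60 V vs Ag/AgCl to 2.1 F mol⁻¹, n-Bu4NPF6 (0.1 M), 2,6-lutidine (3 equiv), MeCN/HFIP 4:1, 5 mM, 0 °C, Ar; then 2 h at rt without current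
Reagents that add atoms: none (net loss of H2, evolved at the cathode)
Why: Proposed new method: base-assisted anodic 2e⁻/2H⁺ oxidation of the 4-alkyl-2,6-dimethoxyphenol, the most easily oxidised site (estimated several hundred mV below the chelated flavone phenols), gives the phenoxyl radical and then the p-quinone methide, which the neighbouring 3'-OH captures by 6-exo-trig 1,6-oxa-Michael addition; the existing ether stereocentre places aryl and CH2OH both pseudo-equatorial (trans), and any cis isomer can re-open to the quinone methide under lutidine/HFIP and drain to the more stable trans isomer, giving the new benzylic centre as R (the old centre is now also designated R only because the ring carbon outranks CH2OH); closest known reactions are Ag2O or DDQ oxidation of 4-alkylsyringols to quinone methides, anodic benzylic alkoxylation of p-alkylphenols, and Ag2CO3-mediated oxidative benzodioxane formation in flavonolignan synthesis.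

## Compound list

1 | 4-bromo-2,6-dimethoxyphenol | COc1cc(Br)cc(OC)c1O | starting material
2 | benzyl bromide | BrCc1ccccc1 | starting material
3 | 2-(benzyloxy)-5-bromo-1,3-dimethoxybenzene | COc1cc(Br)cc(OC)c1OCc1ccccc1 | intermediate
4 | (R)-benzyl glycidyl ether | C1O[C@H]1COCc1ccccc1 | starting material
5 | (2R)-1-(benzyloxy)-3-[4-(benzyloxy)-3,5-dimethoxyphenyl]propan-2-ol | O[C@@H](COCc1ccccc1)Cc1cc(OC)c(OCc2ccccc2)c(OC)c1 | intermediate
6 | 3,4-dihydroxy-5-methoxybenzaldehyde (5-hydroxyvanillin) | COc1cc(C=O)cc(O)c1O | starting material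
7 | 3-hydroxy-5-methoxy-4-{[(2S)-1-(benzyloxy)-3-[4-(benzyloxy)-3,5-dimethoxyphenyl]propan-2-yl]oxy}benzaldehyde | COc1cc(C=O)cc(O)c1O[C@H](COCc1ccccc1)Cc1cc(OC)c(OCc2ccccc2)c(OC)c1 | intermediate
8 | 1-[2,4-bis(benzyloxy)-6-hydroxyphenyl]ethanone | CC(=O)c1c(O)cc(OCc2ccccc2)cc1OCc1ccccc1 | starting material
9 | (E)-2'-hydroxy-4',6'-bis(benzyloxy)chalcone bearing the 3-hydroxy-5-methoxy-4-[(2S)-alkoxy]phenyl B-ring | COc1cc(/C=C/C(=O)c2c(O)cc(OCc3ccccc3)cc2OCc2ccccc2)cc(O)c1O[C@H](COCc1ccccc1)Cc1cc(OC)c(OCc2ccccc2)c(OC)c1 | intermediate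
10 | 5,7-bis(benzyloxy)flavone with the 3'-hydroxy-5'-methoxy-4'-[(2S)-alkoxy] B-ring | COc1cc(-c2cc(=O)c3c(OCc4ccccc4)cc(OCc4ccccc4)cc3o2)cc(O)c1O[C@H](COCc1ccccc1)Cc1cc(OC)c(OCc2ccccc2)c(OC)c1 | intermediate
11 | 5,7-dihydroxy-2-(3-hydroxy-4-{[(2S)-1-hydroxy-3-(4-hydroxy-3,5-dimethoxyphenyl)propan-2-yl]oxy}-5-methoxyphenyl)-4H-chromen-4-one | COc1cc(-c2cc(=O)c3c(O)cc(O)cc3o2)cc(O)c1O[C@H](CO)Cc1cc(OC)c(O)c(OC)c1 | intermediate
12 | palstatin | COc1cc([C@H]2Oc3cc(-c4cc(=O)c5c(O)cc(O)cc5o4)cc(OC)c3O[C@@H]2CO)cc(OC)c1O | target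

## Summary

Total steps: 7. Longest linear sequence: 7 (1 → 3 → 5 → 7 → 9 → 10 → 11 → 12).

Steps most likely to fail:

1. **Step 7 (proposed anodic quinone-methide cyclisation).** Risks are over-oxidation of the product's own syringyl phenol, competing oxidation of the flavone 7-phenolate, and incomplete cis → trans equilibration. Fallback (known chemistry): close the benzodioxane before the flavone exists with a stoichiometric oxidant. Debenzylate 7 (BCl3/pentamethylbenzene), oxidise with Ag2O (established for 4-alkylsyringol → quinone methide) and equilibrate to trans with mild acid. Then build the flavone on the benzodioxane aldehyde with the bis-MOM acetophenone (Claisen–Schmidt, I2/DMSO, HCl/MeOH), as in classical flavonolignan endgames.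
2. **Step 3 (Mitsunobu on a free catechol with a di-ortho-substituted phenol).** Risks are alkylation at the 3-OH, catechol–phosphorane formation and low conversion. Fallback: pre-differentiate the catechol as 3-(benzyloxy)-4-hydroxy-5-methoxybenzaldehyde by dianion benzylation (NaH 2.2 equiv, DMSO; BnBr 1 equiv), so a single phenol enters the Mitsunobu. The extra benzyl group is removed in step 6.
3. **Step 5 (I2/DMSO with a free electron-rich phenol and benzyl ethers).** Risks are ring iodination and partial debenzylation. Fallback: Baker–Venkataraman construction. Pinnick-oxidise the O-benzylated aldehyde to the acid, esterify onto the 2'-OH of 8, rearrange with KOH/pyridine to the 1,3-diketone, and cyclodehydrate with AcOH/H2SO4.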